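**Remark on the chemistry.** Unprimed locants refer to unit 1 (rings A, C, B), double-primed locants to rings D and E of unit 2, and triple-primed locants to its aryl ring F. The diketone 8 is assumed to react through its enol form, the normal state of a 1,3-diaryl-1,3-diketone in solution. Compounds 8 and 9 were checked atom by atom against rings D, E and F of the target and needed no correction. The spectator groups of 8 are kept for these reasons:
- The methyl group on O5'' is the ether least prone to oxidative dealkylation, and it later falls to BCl3 through chelation with the C4'' carbonyl.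
- The isopropyl group on O4''' sits on a ring that is not oxidised, and its oxygen makes the enol oxygen on C2'' a better nucleophile.
- The tert-butyl ester is inert to enolates and is removed without base.

## Structural features

The target is a biflavone ether with no stereocentre. Unit 1 (benzo ring A, pyranone ring C, aryl ring B) and unit 2 (benzo ring D, pyranone ring E, aryl ring F) are both 5-hydroxy-7-methoxyflavones. They are joined only by the diaryl ether oxygen between C4' of ring B and C8'' of ring D, and ring F carries a 4'''-hydroxyl. Three phenols must end free (the 5- and 5''-hydroxyls, each hydrogen-bonded to its C4 carbonyl, and the 4'''-hydroxyl) beside two methyl ethers (O7, O7''), so the oxygens must be told apart throughout. Ring D is the crowded part: C4a'' (acyl), C5'' (OH), C7'' (OMe), C8'' (OAr) and C8a'' (O1'') are all substituted and only C6'' carries hydrogen. The ether oxygen at C8'' lies between the C7'' methoxy group and O1'', so arylating an intact 8-hydroxyflavone is hindered; this is the real difficulty. Fragile features are the 4-pyranone rings (opened by hot aqueous alkali), the free phenols (above all ring D, whose oxygens at C5'' and C8'' are para and quinone-prone), and the methyl ethers that must survive the final dealkylation. The key step uses the fact that, without O1'', ring D is a 2,4,5-trioxygenated aryl ketone in which C8a'' is a C–H carbon between C4a'' and C8''. This easily oxidised hydroquinone-ether pattern arises from para-hydroxylation of a 2-hydroxy-4-methoxyacetophenone, and the O1''–C8a'' bond can then be made by oxidation, with the enol oxygen of a 1,3-diketone on C4a'' as the nucleophile.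

## Logic of the disconnections

**15 ⇒ 14.** The O–alkyl bonds at O4''' and O5'' are cut. These two phenols would interfere with the enolate, acid chloride and anodic chemistry, so they are unmasked last. The forward step needs one Lewis acid that removes a secondary alkyl ether and a methyl ether peri to a carbonyl while leaving the O7 and O7'' methyl ethers and the diaryl ether.

**14 ⇒ 13.** The O1–C2 bond of ring C is cut. This opens unit 1 to a 1,3-diketone on a ring A with two equivalent phenols, so no regiochemical question arises. The forward cyclodehydration must be mild enough for the ethers of unit 2.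

**13 ⇒ 10 + 11 (through 12).** The C2–C3 bond of unit 1 is cut. Ring A becomes the purchasable 11 and ring B is left with a carboxyl group. The forward step must acylate the polyanion of 11 on carbon without touching the pyranone of unit 2.

**10 ⇒ 9.** The ester O–C(tert-butyl) bond is cut. The carboxyl stays masked through enolate chemistry and electrolysis by a group that acid alone removes.

**9 ⇒ 8.** The O1''–C8a'' bond is cut, opening ring E. The crowded tetra-oxygenated ring D becomes a trioxygenated ring whose aryl ether was made at an unhindered phenol. The forward step must be an oxidative C–H/O–H closure at C8a'' and not at the methoxy-bearing C5''.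

**8 ⇒ 6 + 7.** The C2''–C3'' bond is cut. This gives a methyl ketone and a non-enolisable ester carrying ring F. The forward crossed Claisen condensation must spare the tert-butyl ester.

**6 ⇒ 5.** The O5''–CH3 bond is cut. Capping this oxygen stops it from becoming the ring oxygen and protects the hydroquinone pattern; the forward step alkylates a chelated phenol.

**5 ⇒ 3 + 4.** The O–C4' bond of the diaryl ether is cut. The nucleophile is an unhindered, unchelated phenoxide and the electrophile a para-activated aryl fluoride. The forward SNAr must distinguish the two phenols of 3.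

**3 ⇒ 1 (through 2).** The C8''–O bond is cut. The oxygen is introduced para to the phenol of a cheap 2-hydroxy-4-methoxy ketone, and the forward step relies on the para selectivity of persulfate oxidation.

## Other disconnections considered

**Alternative 1:** The cut is the C4a–C8a bond of ring A. In the forward direction Mg(OMe)2 opens the lactone of the 6-(2,4-dioxo-4-arylbutyl)-4-methoxy-2-pyranone A2. The magnesium-chelated C4a methylene carbanion then acylates the freed ester carbon C8a (intramolecular Claisen condensation), and enolisation gives the acylphloroglucinol diketone A1.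
- In favour: the pyranone methoxy group becomes the O7 methyl ether and the two flanking oxygens appear directly as free phenols, so ring A needs no protecting group. A1 is one cyclodehydration away from the flavone of unit 1.
- Against: the strategic step is spent on the one ring that can be bought (11 in the chosen plan). A2 is a sensitive polycarbonyl chain that can also fold by aldol pathways. Ring D of A1 still lacks the C4a'' acyl group and ring E, so after the key step the sequence needs ring C closure, debenzylation, C-acylation of ring D (where C6'', para to the freed phenol, competes with C4a''), a second diketone, ring E closure and demethylation.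
- Comparison: on precedent this alternative is the better, since biomimetic Claisen cyclisation of pyranone-masked polyketides is a known two-electron reaction class whereas the chosen key step is not. In needing no protecting group on ring A the two plans are equal. On structure it forms a C–C bond and a carbocycle but leaves the crowded ring D problem untouched, and on step economy it is clearly longer both before and after its key step.

**Alternative 2:** The cut is the C4''–C4a'' bond of ring E. In the forward direction the carboxyl group of the (Z)-3-aryl-3-aryloxyacrylic acid A4 is activated (P2O5 in MeSO3H, or as the acid chloride) and acylates ring D at C4a'', giving the protected biflavone A3 (the 5''-O-methyl-4'''-O-benzyl ether of the target).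
- In favour: this is the classical closure of a β-aryloxycinnamic acid to a flavone. C4a'' is ortho to O1'' and to the C5'' methoxy group and para to the C7'' methoxy group, so the most nucleophilic carbon of ring D reacts. The other position ortho to O1'' is blocked by the aryloxy group, so the regiochemistry is unambiguous. Only one deprotection follows.
- Against: unit 1, the diaryl ether and a ring D phenol whose hydroxyl at C8a'' stands next to the C8'' aryloxy group must all exist beforehand, so the crowded 1,2,3-trioxygenated ether has to be made by other means. The hindered phenol must add to an arylpropiolate with the Z geometry. The strong acid of the closure can reverse that addition or remove the benzyl group.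
- Comparison: on regiochemical certainty and electronic matching this alternative is the better, because the chosen plan asks the least activated carbon of ring D to react. Its one-step endgame is also better than the four steps of the chosen plan. The chosen plan is better in how the C8'' ether arises (SNAr at an unhindered phenol). Overall length is expected to be similar or longer because the ring D phenol needs its own sequence.

**Alternative 3:** The cuts are C8''–C8a'' and C5''–C4a'' of ring D. In the forward direction the 4-aryloxy-1,3-dimethoxy-1-silyloxybutadiene A6 adds across C5=C6 of the sulfinylpyranone A7, with the nucleophilic diene terminus C8'' bonding to the electrophilic C6 of the pyranone. Loss of 4-methylbenzenesulfenic acid and methoxytrimethylsilane then aromatises ring D to the 5-hydroxyflavone ester A5.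
- In favour: two C–C bonds and a ring form in one step, and all four heteroatom substituents of ring D are placed by the components. The hindered C8'' ether is carried in as an enol ether and is never made on a crowded arene. The 5''-hydroxyl emerges free, so no late demethylation is needed.
- Against: a 4-pyranone is a reluctant dienophile even with sulfinyl activation. A6 is a hydrolytically labile diene whose terminal aryloxy group disfavours the s-cis conformer. Both components need several steps each. The later steps on A5 must handle a methyl ester beside a free chelated phenol.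
- Comparison: in avoiding etherification of a hindered phenol the two plans are equal. In skeletal gain per step, in the security of the oxygenation pattern and in delivering the 5''-hydroxyl free, this alternative is the better. The chosen plan is shorter and uses only robust, purchasable building blocks before its key step. Both key steps rest on limited precedent for their exact substrate class, so neither is clearly safer mechanistically.

Key step: step 5

## Route

Step 1
Reactants: 1 paeonol (1-(2-hydroxy-4-methoxyphenyl)ethanone)
Product: 3 1-(2,5-dihydroxy-4-methoxyphenyl)ethanone, via potassium aryl sulfate 2 (not isolated)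
Conditions: K2S2O8, aq KOH, 15 °C; then HCl, 90 °C
Reagents that add atoms: potassium peroxodisulfate, [K+].[K+].[O-]S(=O)(=O)OOS(=O)(=O)[O-]
Why: Elbs persulfate oxidation: the phenoxide of 1 attacks a peroxide oxygen through C5', the free position para to the phenoxide oxygen, giving the aryl sulfate 2, which hot acid hydrolyses to the hydroquinone 3. Conversion is expected to be incomplete, and unreacted 1 is extracted before the hydrolysis.

Step 2
Reactants: 3 1-(2,5-dihydroxy-4-methoxyphenyl)ethanone; 4 tert-butyl 4-fluorobenzoate
Product: 5 tert-butyl 4-(5-acetyl-4-hydroxy-2-methoxyphenoxy)benzoate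
Conditions: K2CO3 (1.2 equiv), DMSO, 120 °C, argon
Reagents that add atoms: none
Why: SNAr: the 5'-hydroxyl is the only unchelated phenol and the more acidic one, so its phenoxide displaces fluoride para to the ester through a Meisenheimer intermediate. The 2'-hydroxyl, hydrogen-bonded to the acetyl group, stays free, and the tert-butyl ester is inert to carbonate.

Step 3
Reactants: 5 tert-butyl 4-(5-acetyl-4-hydroxy-2-methoxyphenoxy)benzoate
Product: 6 tert-butyl 4-(5-acetyl-2,4-dimethoxyphenoxy)benzoate
Conditions: MeI, K2CO3, DMF, 40 °C
Reagents that add atoms: iodomethane, CI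
Why: Williamson ether synthesis (SN2 on iodomethane) at the remaining chelated phenol. Capping O5'' prevents this oxygen from later becoming the pyranone oxygen and turns the hydroquinone pattern into its diether.

Step 4
Reactants: 6 tert-butyl 4-(5-acetyl-2,4-dimethoxyphenoxy)benzoate; 7 methyl 4-isopropoxybenzoate
Product: 8 tert-butyl 4-{5-[3-(4-isopropoxyphenyl)-3-oxopropanoyl]-2,4-dimethoxyphenoxy}benzoate
Conditions: LiN(SiMe3)2 (2.5 equiv), THF, −78 °C → rt; aq HCl
Reagents that add atoms: none
Why: Crossed Claisen condensation: the lithium enolate of the methyl ketone 6 acylates the non-enolisable methyl ester 7, and deprotonation of the 1,3-diketone by the second equivalent of base drives the equilibrium. The hindered tert-butyl ester should not be attacked under these conditions.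

Step 5
Reactants: 8 tert-butyl 4-{5-[3-(4-isopropoxyphenyl)-3-oxopropanoyl]-2,4-dimethoxyphenoxy}benzoate
Product: 9 tert-butyl 4-{[2-(4-isopropoxyphenyl)-5,7-dimethoxy-4-oxo-4H-chromen-8-yl]oxy}benzoate
Conditions: undivided cell, glassy-carbon anode, Pt cathode, constant current 2 mA cm−2, 2.2 F mol−1, n-Bu4NPF6 (0.1 M), (CF3)2CHOH, 0.01 M in 8, 20 °C, argon
Reagents that add atoms: none
Why: Proposed new method: ring D of 8, a 1,2,4-trioxygenated benzene with para oxygens at C5'' and C8'', should lose an electron first at the carbon anode; (CF3)2CHOH stabilises the arene radical cation, does not compete as a nucleophile, and breaks the internal hydrogen bond of the enolised diketone so that the rotamer with the C2'' oxygen next to C8a'' is populated. That oxygen, made more nucleophilic by the para isopropoxy group of ring F, adds to C8a''; the adduct radical loses a second electron, and loss of the C8a'' and enol protons gives the aromatic 4-pyranone, while the two protons are reduced to H2 at the platinum cathode, so no chemical oxidant is needed. The closest known reaction types are anodic dehydrogenative C–H/O–H cyclisations of biaryl-2-carboxylic acids to benzo[c]chromen-6-ones, oxidative closure of 2-hydroxybenzophenones to xanthones, and oxidative closure of enolisable α-aryl ketones to benzofurans; closure of a 4-pyranone by an enol oxygen onto an arene C–H has not been shown. Ring E closes in the 6-endo-trig mode (the C4a''–C8a'' bond lies inside the new ring), ipso closure at C4a'' or closure through C3'' would give strained small rings, and no stereocentre is formed. The first selectivity needed is electron removal from ring D and not from ring F or ring B, which is secured because ring F has one oxygen and a para carbonyl and ring B carries an ester. The second is attack at C8a'' and not at the methoxy-bearing C5'': only the C8a'' adduct can aromatise by proton loss, whereas the C5'' adduct is a mixed ketal that should mainly revert in this non-nucleophilic medium. The third is ring closure in preference to coupling of two molecules at C6'', which is favoured by high dilution and by the two methoxy groups flanking C6''. Because 9 carries one more oxygen on ring D and may be oxidised further, the charge is limited and the electrolysis is stopped short of full conversion; no pyridine-type base is added, since such bases add to arene radical cations.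

Step 6
Reactants: 9 tert-butyl 4-{[2-(4-isopropoxyphenyl)-5,7-dimethoxy-4-oxo-4H-chromen-8-yl]oxy}benzoate
Product: 10 4-{[2-(4-isopropoxyphenyl)-5,7-dimethoxy-4-oxo-4H-chromen-8-yl]oxy}benzoic acid
Conditions: CF3CO2H/CH2Cl2 (1:3), anisole (5 equiv), 0 °C → rt
Reagents that add atoms: none
Why: Acidolysis of the tert-butyl ester with loss of the tert-butyl cation, which anisole intercepts so that it cannot alkylate C6''. The alkyl aryl ethers, the diaryl ether and the 4-pyranone are stable to CF3CO2H at room temperature.

Step 7
Reactants: 10 4-{[2-(4-isopropoxyphenyl)-5,7-dimethoxy-4-oxo-4H-chromen-8-yl]oxy}benzoic acid; 11 1-(2,6-dihydroxy-4-methoxyphenyl)ethanone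
Product: 13 1-(2,6-dihydroxy-4-methoxyphenyl)-3-(4-{[2-(4-isopropoxyphenyl)-5,7-dimethoxy-4-oxo-4H-chromen-8-yl]oxy}phenyl)propane-1,3-dione, via acid chloride 12 (not isolated)
Conditions: (COCl)2, cat. DMF, CH2Cl2, 0 °C → rt, evaporation; then 11, LiN(SiMe3)2 (4.2 equiv), THF, −78 °C → rt; aq HCl
Reagents that add atoms: none
Why: Acid chloride formation, then Claisen-type C-acylation of the trilithium salt (two phenoxides and the enolate) of 11; a fourth equivalent of base deprotonates the diketone as it forms. Any O-acylated material should rearrange to the same diketone under the excess base (Baker–Venkataraman shift), and the pyranone of unit 2 has no acidic C–H and an aryl-shielded C2''.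

Step 8
Reactants: 13 1-(2,6-dihydroxy-4-methoxyphenyl)-3-(4-{[2-(4-isopropoxyphenyl)-5,7-dimethoxy-4-oxo-4H-chromen-8-yl]oxy}phenyl)propane-1,3-dione
Product: 14 5-hydroxy-2-(4-{[2-(4-isopropoxyphenyl)-5,7-dimethoxy-4-oxo-4H-chromen-8-yl]oxy}phenyl)-7-methoxy-4H-chromen-4-one
Conditions: AcOH, cat. H2SO4, 70 °C
Reagents that add atoms: none
Why: Acid-catalysed cyclodehydration of a 2-hydroxyaryl 1,3-diketone: one of the two equivalent phenols of ring A adds to the C2 carbonyl and water is lost, while the other remains as the chelated 5-hydroxyl. Partial loss of the isopropyl group would be harmless because step 9 removes it.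

Step 9
Reactants: 14 5-hydroxy-2-(4-{[2-(4-isopropoxyphenyl)-5,7-dimethoxy-4-oxo-4H-chromen-8-yl]oxy}phenyl)-7-methoxy-4H-chromen-4-one
Product: 15 5-hydroxy-8-[4-(5-hydroxy-7-methoxy-4-oxo-4H-chromen-2-yl)phenoxy]-2-(4-hydroxyphenyl)-7-methoxy-4H-chromen-4-one (CNP0415865.0)
Conditions: BCl3 (1 M in CH2Cl2, 6 equiv), CH2Cl2, −78 °C → rt; then MeOH, aq NaHCO3
Reagents that add atoms: none
Why: Lewis acid ether cleavage: BCl3 removes the secondary isopropyl group by ionisation of its O–C bond and the 5''-methyl group through a six-membered chelate with the C4'' carbonyl. The unchelated O7 and O7'' methyl ethers and the diaryl ether should not be cleaved at or below room temperature.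

## Compound list

1 | paeonol, 1-(2-hydroxy-4-methoxyphenyl)ethanone | CC(=O)c1ccc(OC)cc1O | starting material
2 | potassium 5-acetyl-4-hydroxy-2-methoxyphenyl sulfate | CC(=O)c1cc(OS(=O)(=O)[O-])c(OC)cc1O.[K+] | intermediate
3 | 1-(2,5-dihydroxy-4-methoxyphenyl)ethanone | CC(=O)c1cc(O)c(OC)cc1O | intermediate
4 | tert-butyl 4-fluorobenzoate | CC(C)(C)OC(=O)c1ccc(F)cc1 | starting material
5 | tert-butyl 4-(5-acetyl-4-hydroxy-2-methoxyphenoxy)benzoate | CC(=O)c1cc(Oc2ccc(cc2)C(=O)OC(C)(C)C)c(OC)cc1O | intermediate
6 | tert-butyl 4-(5-acetyl-2,4-dimethoxyphenoxy)benzoate | CC(=O)c1cc(Oc2ccc(cc2)C(=O)OC(C)(C)C)c(OC)cc1OC | intermediate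
7 | methyl 4-isopropoxybenzoate | COC(=O)c1ccc(OC(C)C)cc1 | starting material
8 | tert-butyl 4-{5-[3-(4-isopropoxyphenyl)-3-oxopropanoyl]-2,4-dimethoxyphenoxy}benzoate | CC(C)Oc1ccc(cc1)C(=O)CC(=O)c1cc(Oc2ccc(cc2)C(=O)OC(C)(C)C)c(OC)cc1OC | intermediate
9 | tert-butyl 4-{[2-(4-isopropoxyphenyl)-5,7-dimethoxy-4-oxo-4H-chromen-8-yl]oxy}benzoate | CC(C)Oc1ccc(cc1)-c1cc(=O)c2c(OC)cc(OC)c(Oc3ccc(cc3)C(=O)OC(C)(C)C)c2o1 | intermediate
10 | 4-{[2-(4-isopropoxyphenyl)-5,7-dimethoxy-4-oxo-4H-chromen-8-yl]oxy}benzoic acid | CC(C)Oc1ccc(cc1)-c1cc(=O)c2c(OC)cc(OC)c(Oc3ccc(cc3)C(=O)O)c2o1 | intermediate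
11 | 1-(2,6-dihydroxy-4-methoxyphenyl)ethanone | CC(=O)c1c(O)cc(OC)cc1O | starting material
12 | 4-{[2-(4-isopropoxyphenyl)-5,7-dimethoxy-4-oxo-4H-chromen-8-yl]oxy}benzoyl chloride | CC(C)Oc1ccc(cc1)-c1cc(=O)c2c(OC)cc(OC)c(Oc3ccc(cc3)C(Cl)=O)c2o1 | intermediate
13 | 1-(2,6-dihydroxy-4-methoxyphenyl)-3-(4-{[2-(4-isopropoxyphenyl)-5,7-dimethoxy-4-oxo-4H-chromen-8-yl]oxy}phenyl)propane-1,3-dione | COc1cc(O)c(C(=O)CC(=O)c2ccc(Oc3c(OC)cc(OC)c4c(=O)cc(-c5ccc(OC(C)C)cc5)oc34)cc2)c(O)c1 | intermediate
14 | 5-hydroxy-2-(4-{[2-(4-isopropoxyphenyl)-5,7-dimethoxy-4-oxo-4H-chromen-8-yl]oxy}phenyl)-7-methoxy-4H-chromen-4-one | COc1cc(O)c2c(=O)cc(-c3ccc(Oc4c(OC)cc(OC)c5c(=O)cc(-c6ccc(OC(C)C)cc6)oc45)cc3)oc2c1 | intermediate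
15 | 5-hydroxy-8-[4-(5-hydroxy-7-methoxy-4-oxo-4H-chromen-2-yl)phenoxy]-2-(4-hydroxyphenyl)-7-methoxy-4H-chromen-4-one | COc1cc(O)c2c(=O)cc(-c3ccc(Oc4c(OC)cc(O)c5c(=O)cc(-c6ccc(O)cc6)oc45)cc3)oc2c1 | target

## Step count and least certain steps

Total: 9 steps. Longest linear sequence: 9 steps (1 → 15); 4, 7 and 11 are purchased.

**Step 5 (key step, proposed new method).**
- What may go wrong: the enol oxygen may add at the methoxy-bearing C5'' and the ring be diverted to quinone-ketal material. The more electron-rich product may be oxidised further. Two radical cations may couple instead of cyclising.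
- Fallback with known chemistry, from 11 back to 9: the polyanion of 11 (LiN(SiMe3)2, THF) is acylated with 4-isopropoxybenzoyl chloride F1 to 1-(2,6-dihydroxy-4-methoxyphenyl)-3-(4-isopropoxyphenyl)propane-1,3-dione F2. Cyclodehydration (AcOH, cat. H2SO4) gives 5-hydroxy-2-(4-isopropoxyphenyl)-7-methoxy-4H-chromen-4-one F3. Elbs oxidation (K2S2O8, aq KOH/pyridine, then HCl), which attacks para to the 5-hydroxyl, gives through the potassium 8-sulfate F4 the 5,8-dihydroxy-2-(4-isopropoxyphenyl)-7-methoxy-4H-chromen-4-one F5. SNAr of its unchelated 8-phenoxide on 4 (K2CO3, DMSO, argon) gives tert-butyl 4-{[5-hydroxy-2-(4-isopropoxyphenyl)-7-methoxy-4-oxo-4H-chromen-8-yl]oxy}benzoate F6. Methylation of the chelated 5-hydroxyl (MeI, K2CO3, acetone, reflux) gives 9. The weak point of this detour is the arylation of the hindered 8-oxygen.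

**Step 2.**
- What may go wrong: slow substitution at the only moderately activated fluoride, air oxidation of the hydroquinone monoanion at 120 °C, and some arylation of the chelated phenol.
- Fallback, from 1 back to 6 (it also bypasses steps 1 and 3): N-bromosuccinimide in MeCN brominates 1 para to the hydroxyl to 1-(5-bromo-2-hydroxy-4-methoxyphenyl)ethanone F7. Methylation (MeI, K2CO3, DMF) gives 1-(5-bromo-2,4-dimethoxyphenyl)ethanone F8. Ullmann ether coupling with tert-butyl 4-hydroxybenzoate F9 (CuI, picolinic acid, K3PO4, DMSO, 90 °C) gives 6.

**Step 4.**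
- What may go wrong: incomplete acylation by the electron-rich methyl ester, attack of the enolate on the tert-butyl ester of a second molecule, or retro-Claisen cleavage on work-up.
- Fallback, from 6 back to 8: the lithium enolate of 6 (LiN(iPr)2, THF, −78 °C) adds to 4-isopropoxybenzaldehyde F10 to give the racemic aldol tert-butyl 4-{5-[3-hydroxy-3-(4-isopropoxyphenyl)propanoyl]-2,4-dimethoxyphenoxy}benzoate F11. Oxidation of the secondary alcohol with 2-iodoxybenzoic acid (EtOAc, 75 °C) gives 8.

**Step 7.**
- What may go wrong: O-acylation or double acylation of the polyanion, poor solubility of the polylithium salt, and hydrolysis of the acid chloride before it reacts.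
- Fallback, from 10 (through 12) and 11 back to 13: 12 is added to an excess of 11 in pyridine/CH2Cl2 at 0 °C to give the mono-ester 2-acetyl-3-hydroxy-5-methoxyphenyl 4-{[2-(4-isopropoxyphenyl)-5,7-dimethoxy-4-oxo-4H-chromen-8-yl]oxy}benzoate F12. A Baker–Venkataraman shift (t-BuOK, THF, 0 °C → rt) moves the aroyl group to carbon and gives 13.

## Further compounds

F1 | step 5 | 4-isopropoxybenzoyl chloride | CC(C)Oc1ccc(cc1)C(Cl)=O
F2 | step 5 | 1-(2,6-dihydroxy-4-methoxyphenyl)-3-(4-isopropoxyphenyl)propane-1,3-dione | COc1cc(O)c(C(=O)CC(=O)c2ccc(OC(C)C)cc2)c(O)c1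
F3 | step 5 | 5-hydroxy-2-(4-isopropoxyphenyl)-7-methoxy-4H-chromen-4-one | COc1cc(O)c2c(=O)cc(-c3ccc(OC(C)C)cc3)oc2c1
F4 | step 5 | potassium 5-hydroxy-2-(4-isopropoxyphenyl)-7-methoxy-4-oxo-4H-chromen-8-yl sulfate | COc1cc(O)c2c(=O)cc(-c3ccc(OC(C)C)cc3)oc2c1OS(=O)(=O)[O-].[K+]
F5 | step 5 | 5,8-dihydroxy-2-(4-isopropoxyphenyl)-7-methoxy-4H-chromen-4-one | COc1cc(O)c2c(=O)cc(-c3ccc(OC(C)C)cc3)oc2c1O
F6 | step 5 | tert-butyl 4-{[5-hydroxy-2-(4-isopropoxyphenyl)-7-methoxy-4-oxo-4H-chromen-8-yl]oxy}benzoate | COc1cc(O)c2c(=O)cc(-c3ccc(OC(C)C)cc3)oc2c1Oc1ccc(cc1)C(=O)OC(C)(C)C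
F7 | step 2 | 1-(5-bromo-2-hydroxy-4-methoxyphenyl)ethanone | CC(=O)c1cc(Br)c(OC)cc1O
F8 | step 2 | 1-(5-bromo-2,4-dimethoxyphenyl)ethanone | CC(=O)c1cc(Br)c(OC)cc1OC
F9 | step 2 | tert-butyl 4-hydroxybenzoate | CC(C)(C)OC(=O)c1ccc(O)cc1
F10 | step 4 | 4-isopropoxybenzaldehyde | CC(C)Oc1ccc(C=O)cc1
F11 | step 4 | tert-butyl 4-{5-[3-hydroxy-3-(4-isopropoxyphenyl)propanoyl]-2,4-dimethoxyphenoxy}benzoate (racemic) | CC(C)Oc1ccc(cc1)C(O)CC(=O)c1cc(Oc2ccc(cc2)C(=O)OC(C)(C)C)c(OC)cc1OC
F12 | step 7 | 2-acetyl-3-hydroxy-5-methoxyphenyl 4-{[2-(4-isopropoxyphenyl)-5,7-dimethoxy-4-oxo-4H-chromen-8-yl]oxy}benzoate | CC(=O)c1c(O)cc(OC)cc1OC(=O)c1ccc(Oc2c(OC)cc(OC)c3c(=O)cc(-c4ccc(OC(C)C)cc4)oc23)cc1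
A1 | alternative 1 | 1-{4-[2-(benzyloxy)-4,6-dimethoxyphenoxy]phenyl}-3-(2,6-dihydroxy-4-methoxyphenyl)propane-1,3-dione | COc1cc(O)c(C(=O)CC(=O)c2ccc(Oc3c(OCc4ccccc4)cc(OC)cc3OC)cc2)c(O)c1
A2 | alternative 1 | 6-(4-{4-[2-(benzyloxy)-4,6-dimethoxyphenoxy]phenyl}-2,4-dioxobutyl)-4-methoxy-2H-pyran-2-one | COc1cc(=O)oc(CC(=O)CC(=O)c2ccc(Oc3c(OCc4ccccc4)cc(OC)cc3OC)cc2)c1
A3 | alternative 2 | 2-[4-(benzyloxy)phenyl]-8-[4-(5-hydroxy-7-methoxy-4-oxo-4H-chromen-2-yl)phenoxy]-5,7-dimethoxy-4H-chromen-4-one | COc1cc(O)c2c(=O)cc(-c3ccc(Oc4c(OC)cc(OC)c5c(=O)cc(-c6ccc(OCc7ccccc7)cc6)oc45)cc3)oc2c1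
A4 | alternative 2 | (2Z)-3-[4-(benzyloxy)phenyl]-3-{2-[4-(5-hydroxy-7-methoxy-4-oxo-4H-chromen-2-yl)phenoxy]-3,5-dimethoxyphenoxy}prop-2-enoic acid | COc1cc(O)c2c(=O)cc(-c3ccc(Oc4c(OC)cc(OC)cc4O/C(=C\C(=O)O)c4ccc(OCc5ccccc5)cc4)cc3)oc2c1
A5 | alternative 3 | methyl 4-({2-[4-(benzyloxy)phenyl]-5-hydroxy-7-methoxy-4-oxo-4H-chromen-8-yl}oxy)benzoate | COC(=O)c1ccc(Oc2c(OC)cc(O)c3c(=O)cc(-c4ccc(OCc5ccccc5)cc4)oc23)cc1
A6 | alternative 3 | methyl 4-{[2,4-dimethoxy-4-(trimethylsilyloxy)buta-1,3-dien-1-yl]oxy}benzoate (mixture of double-bond isomers) | COC(=O)c1ccc(OC=C(OC)C=C(OC)O[Si](C)(C)C)cc1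
A7 | alternative 3 | 2-[4-(benzyloxy)phenyl]-5-(4-methylbenzenesulfinyl)-4H-pyran-4-one (racemic at sulfur) | Cc1ccc(cc1)S(=O)c1coc(cc1=O)-c1ccc(OCc2ccccc2)cc1
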